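**Direct plan and its weak points**

A direct plan would join two ready-made bromoarenes at the diaryl ether oxygen. 1,2,3-Tribromobenzene A1 would be borylated and oxidised to 3,4,5-tribromophenol A2 and then protected as the methoxymethyl ether A3 for the coupling. A3 would be metalated between the acetal oxygen and a bromine, moved to copper and coupled oxidatively with the aryloxide of 3,5-dibromo-2-methoxyphenol A4 to give the protected diaryl ether A5 as the last intermediate, which acid would unmask.
- The aryl–oxygen coupling of A3 with A4 would be weak: it joins a di-ortho-substituted arylmetal to a di-ortho-substituted aryloxide through an ortho-bromo arylmetal (aryne loss, halogen–metal scrambling, biaryl homocoupling) and has no close precedent with five C–Br bonds present.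
- The run-up from A1 to A2 would be weak: C–H borylation and oxidation are spent on a simple phenol before any bond of the core exists.
- The methoxymethyl group of A3 and A5 would be weak: it is put on only to direct the metalation and taken off at the end, two steps that build nothing.

**Retrosynthetic overview**

- Locants: ring A carries OH at C1, the bridging O at C2, Br at C3–C5. Ring B carries the bridging O at C1', OMe at C2', Br at C3' and C5'.
- Ring B is not bought as an arene. Its six carbons come from 2-chlorocyclohexanone, the C1'–O bond is made as an sp3 C–O bond by SN2, and the ring is aromatized late, the ketone carbon becoming C2'–OH. The key step forms the C=C bonds of ring B, not an aryl–O bond.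
- Both bromine patterns are the ortho/para pattern of a free phenol oxygen. Ring A is tribrominated while the future bridging oxygen is still a free OH. Ring B is dibrominated at C3'/C5' through the C2'–OH that the aromatization unveils.
- The design needs no arylmetal next to bromine, no metal-mediated aryl–O coupling and no borylation run-up. The single benzyl group comes with the commercial starting material.

Key step: step 3

Assumption: the cyclohexanone intermediates are handled as racemates; the target has no stereocentre, so this has no consequence.

**Route**

Step 1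
Reactants: 1 2-(benzyloxy)phenol
Product: 2 6-(benzyloxy)-2,3,4-tribromophenol
Conditions: Br2 (3.1 equiv), NaOAc (3.3 equiv), AcOH, 15 to 45 °C
Reagents that add atoms: bromine, BrBr
Why: Electrophilic aromatic bromination: the free hydroxyl directs bromine to its ortho and para carbons and the third bromine enters para to the benzyloxy group, so only the C–H ortho to the benzyl ether and meta to the hydroxyl, the least activated and most shielded position, should remain, while sodium acetate takes up HBr and spares the benzyl ether.

Step 2
Reactants: 2 6-(benzyloxy)-2,3,4-tribromophenol; 3 2-chlorocyclohexan-1-one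
Product: 4 2-[6-(benzyloxy)-2,3,4-tribromophenoxy]cyclohexan-1-one (racemic)
Conditions: K2CO3 (1.5 equiv), 3 (1.3 equiv), DMF, 60 °C
Reagents that add atoms: none
Why: Williamson ether synthesis by SN2 displacement at an α-chloro ketone, which the adjacent carbonyl accelerates enough for the hindered tribromophenoxide, whose low basicity should in turn suppress enolisation and Favorskii pathways of 3; the new stereocentre forms as a racemate and is erased in step 3.

Step 3
Reactants: 4 2-[6-(benzyloxy)-2,3,4-tribromophenoxy]cyclohexan-1-one
Product: 6 2-[6-(benzyloxy)-2,3,4-tribromophenoxy]phenol, via 6-aryloxycyclohex-2-en-1-one 5 (not isolated)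
Conditions: Pd(OCOCF3)2 (5 mol%), 2-(dimethylamino)pyridine (10 mol%), TsOH·H2O (20 mol%), O2 (1 atm), DMSO, 80 °C
Reagents that add atoms: none
Why: Divalent palladium should palladate the ketone α-carbon through its enol, β-hydride elimination should give enone 5, and O2 should return the palladium hydride to the active catalyst; a second palladation and β-hydride elimination then gives a cyclohexadienone that tautomerizes irreversibly to phenol 6. The closest known reaction type is the aerobic palladium-catalysed dehydrogenation of substituted cyclohexanones to phenols. No ring is closed: the six carbons of ring B are already a ring in 3, and the step turns this cyclohexanone into an arene, which converts the alkyl aryl ether at C1' into the doubly ortho-substituted diaryl ether without any aryl–oxygen coupling. No stereocentre is formed, and the racemic centre C1' of 4 is erased. The step needs C–H over C–Br selectivity, which the oxidative conditions should secure because O2 reoxidises zerovalent palladium faster than it can insert into the three flanked C–Br bonds of ring A, and the aryloxy group is never β to a carbon that carries palladium, so it cannot be lost by β-elimination. Either α-carbon may be dehydrogenated first, since the isomeric enone converges on the same phenol.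

Step 4
Reactants: 6 2-[6-(benzyloxy)-2,3,4-tribromophenoxy]phenol
Product: 7 2-[6-(benzyloxy)-2,3,4-tribromophenoxy]-4,6-dibromophenol
Conditions: NBS (2.05 equiv), MeCN, 0 °C to rt, dark
Reagents that add atoms: N-bromosuccinimide, O=C1CCC(=O)N1Br
Why: Electrophilic aromatic bromination: the free hydroxyl on ring B directs both bromines to its ortho and para carbons (C3' and C5'), whereas ring A carries three bromines and a single flanked C–H and the benzyl ring is not activated, so neither should compete at this stoichiometry.

Step 5
Reactants: 7 2-[6-(benzyloxy)-2,3,4-tribromophenoxy]-4,6-dibromophenol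
Product: 8 1-(benzyloxy)-3,4,5-tribromo-2-(3,5-dibromo-2-methoxyphenoxy)benzene
Conditions: MeI (1.5 equiv), K2CO3 (2 equiv), DMF, rt
Reagents that add atoms: iodomethane, CI
Why: Williamson ether synthesis: carbonate deprotonates the acidic dibromophenol, the only free hydroxyl in the molecule, and the phenoxide is methylated by SN2 on iodomethane.

Step 6
Reactants: 8 1-(benzyloxy)-3,4,5-tribromo-2-(3,5-dibromo-2-methoxyphenoxy)benzene
Product: 9 3,4,5-tribromo-2-(3,5-dibromo-2-methoxyphenoxy)phenol
Conditions: BCl3 (2.5 equiv), pentamethylbenzene (3 equiv), CH2Cl2, −78 °C; then H2O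
Reagents that add atoms: none
Why: Lewis acid cleavage of the aryl benzyl ether: BCl3 binds the ether oxygen and the benzyl cation is trapped by pentamethylbenzene in a Friedel–Crafts alkylation, which at −78 °C should be much faster than cleavage of the methyl ether or the diaryl ether and, unlike hydrogenolysis, leaves the five C–Br bonds alone.

**Compound list**

1 | 2-(benzyloxy)phenol | Oc1ccccc1OCc1ccccc1 | starting material
2 | 6-(benzyloxy)-2,3,4-tribromophenol | Oc1c(Br)c(Br)c(Br)cc1OCc1ccccc1 | intermediate
3 | 2-chlorocyclohexan-1-one (racemic) | O=C1CCCCC1Cl | starting material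
4 | 2-[6-(benzyloxy)-2,3,4-tribromophenoxy]cyclohexan-1-one (racemic) | O=C1CCCCC1Oc1c(Br)c(Br)c(Br)cc1OCc1ccccc1 | intermediate
5 | 6-[6-(benzyloxy)-2,3,4-tribromophenoxy]cyclohex-2-en-1-one (racemic, not isolated) | O=C1C=CCCC1Oc1c(Br)c(Br)c(Br)cc1OCc1ccccc1 | intermediate
6 | 2-[6-(benzyloxy)-2,3,4-tribromophenoxy]phenol | Oc1ccccc1Oc1c(Br)c(Br)c(Br)cc1OCc1ccccc1 | intermediate
7 | 2-[6-(benzyloxy)-2,3,4-tribromophenoxy]-4,6-dibromophenol | Oc1c(Br)cc(Br)cc1Oc1c(Br)c(Br)c(Br)cc1OCc1ccccc1 | intermediate
8 | 1-(benzyloxy)-3,4,5-tribromo-2-(3,5-dibromo-2-methoxyphenoxy)benzene | COc1c(Br)cc(Br)cc1Oc1c(Br)c(Br)c(Br)cc1OCc1ccccc1 | intermediate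
9 | 3,4,5-tribromo-2-(3,5-dibromo-2-methoxyphenoxy)phenol | COc1c(Br)cc(Br)cc1Oc1c(O)cc(Br)c(Br)c1Br | target

**Step count and risks**

Total step count: 6. Longest linear sequence: 6.

Steps most likely to fail:

1. Step 3 (key step). Zerovalent palladium could insert into the C–Br bonds of ring A before O2 reoxidises it, or the dehydrogenation could stall at the enone stage as the catalyst aggregates. The fallback sets out from 2 and returns at 6; it enters one oxidation level higher and aromatizes without a metal. The phenoxide of 2 would open racemic 7-oxabicyclo[4.1.0]heptan-2-one F1 at the carbon α to the carbonyl (K2CO3, DMF, 80 °C); this attack on F1 should give trans-2-[6-(benzyloxy)-2,3,4-tribromophenoxy]-3-hydroxycyclohexan-1-one F2 as the first product. Under the same conditions F2 would lose water to give 2-[6-(benzyloxy)-2,3,4-tribromophenoxy]cyclohex-2-en-1-one F3 as the enone. Soft enolisation of F3 at the α' carbon (TMSOTf, Et3N, CH2Cl2, 0 °C) would give the cross-conjugated silyl dienol ether {[6-[6-(benzyloxy)-2,3,4-tribromophenoxy]cyclohexa-1,5-dien-1-yl]oxy}trimethylsilane F4 as a 1,3-cyclohexadiene. DDQ (benzene, rt) would dehydrogenate F4 to {2-[6-(benzyloxy)-2,3,4-tribromophenoxy]phenoxy}trimethylsilane F5 as the aryl silyl ether, and dilute HCl in THF would cleave the silyl ether of F5 to give 6.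

2. Step 2. Substitution by the hindered, weakly nucleophilic phenoxide could be slower than base-induced self-condensation or Favorskii rearrangement of the chloro ketone. The fallback sets out from 2 and returns at 4; it replaces the enolisable electrophile by an epoxide and adds an oxidation. The phenoxide of 2 would open cyclohexene oxide F6 by SN2 with inversion (K2CO3, DMF, 110 °C); the opening of F6 should give racemic trans-2-[6-(benzyloxy)-2,3,4-tribromophenoxy]cyclohexan-1-ol F7 as the only diastereomer. Dess–Martin periodinane (CH2Cl2, rt) would then oxidise the secondary alcohol of F7 to give 4.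

3. Step 1. The third bromination, at a carbon flanked by two bromines, could be incomplete, or a fourth bromine could enter the last ring C–H under the forcing needed, with acid loss of the benzyl group as a further drain. The fallback sets out from 1 and returns at 2; it puts the hindered bromine in first by switching the directing power of the two oxygens. Acetylation of 1 (Ac2O, pyridine) would give 2-(benzyloxy)phenyl acetate F8 as the ester. One bromination of F8 para to the benzyloxy group, now the stronger donor (NBS, MeCN, rt), would give 2-(benzyloxy)-5-bromophenyl acetate F9 as the monobromide. Methanolysis of F9 (K2CO3, MeOH) would give 2-(benzyloxy)-5-bromophenol F10 as the free phenol. Two further equivalents of NBS would then brominate F10 ortho and para to the freed hydroxyl to give 2.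

**Further compounds**

F1 | step 3 | 7-oxabicyclo[4.1.0]heptan-2-one (2,3-epoxycyclohexanone; racemic, cis-fused by necessity) | O=C1CCCC2OC12
F2 | step 3 | trans-2-[6-(benzyloxy)-2,3,4-tribromophenoxy]-3-hydroxycyclohexan-1-one (racemic, one enantiomer drawn) | O=C1CCC[C@H](O)[C@H]1Oc1c(Br)c(Br)c(Br)cc1OCc1ccccc1
F3 | step 3 | 2-[6-(benzyloxy)-2,3,4-tribromophenoxy]cyclohex-2-en-1-one | O=C1CCCC=C1Oc1c(Br)c(Br)c(Br)cc1OCc1ccccc1
F4 | step 3 | {[6-[6-(benzyloxy)-2,3,4-tribromophenoxy]cyclohexa-1,5-dien-1-yl]oxy}trimethylsilane | C[Si](C)(C)OC1=CCCC=C1Oc1c(Br)c(Br)c(Br)cc1OCc1ccccc1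
F5 | step 3 | {2-[6-(benzyloxy)-2,3,4-tribromophenoxy]phenoxy}trimethylsilane | C[Si](C)(C)Oc1ccccc1Oc1c(Br)c(Br)c(Br)cc1OCc1ccccc1
F6 | step 2 | cyclohexene oxide (7-oxabicyclo[4.1.0]heptane) | C1CCC2OC2C1
F7 | step 2 | trans-2-[6-(benzyloxy)-2,3,4-tribromophenoxy]cyclohexan-1-ol (racemic, (1R,2R) enantiomer drawn) | O[C@@H]1CCCC[C@H]1Oc1c(Br)c(Br)c(Br)cc1OCc1ccccc1
F8 | step 1 | 2-(benzyloxy)phenyl acetate | CC(=O)Oc1ccccc1OCc1ccccc1
F9 | step 1 | 2-(benzyloxy)-5-bromophenyl acetate | CC(=O)Oc1cc(Br)ccc1OCc1ccccc1
F10 | step 1 | 2-(benzyloxy)-5-bromophenol | Oc1cc(Br)ccc1OCc1ccccc1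
A1 | direct plan | 1,2,3-tribromobenzene | Brc1cccc(Br)c1Br
A2 | direct plan | 3,4,5-tribromophenol | Oc1cc(Br)c(Br)c(Br)c1
A3 | direct plan | 1,2,3-tribromo-5-(methoxymethoxy)benzene | COCOc1cc(Br)c(Br)c(Br)c1
A4 | direct plan | 3,5-dibromo-2-methoxyphenol | COc1c(Br)cc(Br)cc1O
A5 | direct plan | 1,2,3-tribromo-4-(3,5-dibromo-2-methoxyphenoxy)-5-(methoxymethoxy)benzene | COCOc1cc(Br)c(Br)c(Br)c1Oc1cc(Br)cc(Br)c1OC
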